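**Retrosynthetic overview**

- The target is the free phenol of 2,4-dibromo-6-(2,4-dibromophenoxy)phenyl acetate; the last step is acetate methanolysis.
- The strategy rests on ring A, numbered C1 (OH), C2 (Br), C3 (H), C4 (Br), C5 (H), C6 (aryloxy). It is cut at C1–C6 and C4–C5. C1 to C4 are C3 to C6 of 3-acetoxy-4,6-dibromo-2-pyrone, which brings the C1 oxygen and both bromines. C6 and C5 are the two carbons of 2,4-dibromophenyl ethynyl ether. The pyrone O1–C2 unit leaves as CO2.
- The pyrone comes from 3-hydroxy-2-pyrone by 4,6-dibromination and O-acetylation.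
- The ynol ether comes from 2,4-dibromophenol through the 2-bromoethyl ether, the vinyl ether, bromine addition with loss of HBr, and a second loss of HBr with an alkoxide base that leaves the aryl bromides alone.
- Ring B is bought intact; ring A is the only ring formed, in the key step.

Key step: step 7

Assumption: the aryl ethynyl ether is taken to be too labile to store neat, so it is carried into the cycloaddition as a cold, dilute toluene solution.

**Route**

Step 1
Reactants: 1 3-hydroxy-2H-pyran-2-one
Product: 2 4,6-dibromo-3-hydroxy-2H-pyran-2-one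
Conditions: NBS (2.1 equiv), MeCN, 0 °C to rt, dark
Reagents that add atoms: N-bromosuccinimide, O=C1CCC(=O)N1Br
Why: Electrophilic bromination of the enolic hydroxypyrone, in which the C3 hydroxyl activates C4 (ortho-like) and C6 (vinylogous, para-like) as a phenol OH does, while C5 is activated only by the weakly donating lactone oxygen.

Step 2
Reactants: 2 4,6-dibromo-3-hydroxy-2H-pyran-2-one
Product: 3 4,6-dibromo-2-oxo-2H-pyran-3-yl acetate (3-acetoxy-4,6-dibromo-2-pyrone)
Conditions: Ac2O (1.5 equiv), H2SO4 (cat.), CH2Cl2, 0 °C to rt; AcOH removed by toluene azeotrope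
Reagents that add atoms: acetic anhydride, CC(=O)OC(C)=O
Why: Acid-catalysed O-acetylation of an acidic enol; nucleophilic amine catalysts are avoided because a 6-bromo-2-pyrone is open to addition–elimination at C6.

Step 3
Reactants: 4 2,4-dibromophenol; 5 1,2-dibromoethane (5 equiv)
Product: 6 2,4-dibromo-1-(2-bromoethoxy)benzene
Conditions: K2CO3 (2 equiv), MeCN, reflux
Reagents that add atoms: none
Why: Williamson ether synthesis, with excess dibromide to suppress the bis-aryl ether.

Step 4
Reactants: 6 2,4-dibromo-1-(2-bromoethoxy)benzene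
Product: 7 2,4-dibromo-1-(ethenyloxy)benzene
Conditions: KOt-Bu (1.5 equiv), THF, 0 °C to rt
Reagents that add atoms: none
Why: E2 dehydrobromination of a 2-aryloxyethyl bromide, a standard entry to aryl vinyl ethers; potassium tert-butoxide at or below room temperature does not attack aryl bromides.

Step 5
Reactants: 7 2,4-dibromo-1-(ethenyloxy)benzene
Product: 9 (Z)-2,4-dibromo-1-[(2-bromoethenyl)oxy]benzene, via 1,2-dibromoethyl ether 8 (not isolated)
Conditions: Br2 (1.0 equiv), CH2Cl2, −78 °C; then i-Pr2NEt (1.5 equiv), −78 °C to 40 °C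
Reagents that add atoms: bromine, BrBr
Why: Bromine adds to the electron-rich vinyl ether much faster than it substitutes the deactivated dibromoaryl ring, and the amine then removes HBr from the alpha-bromo ether (ionisation to the oxocarbenium ion, loss of the beta proton), the usual route to beta-bromo enol ethers, expected mainly as the Z isomer.

Step 6
Reactants: 9 (Z)-2,4-dibromo-1-[(2-bromoethenyl)oxy]benzene
Product: 10 2,4-dibromo-1-(ethynyloxy)benzene
Conditions: KOt-Bu (1.5 equiv), THF, −20 °C to rt; pH 7 buffer work-up; kept as a cold toluene solution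
Reagents that add atoms: none
Why: Anti-periplanar E2 loss of HBr from the Z-bromo enol ether (vinyl H and Br trans) gives the alkyne; an alkoxide is chosen because alkyllithium or NaNH2 bases would exchange or eliminate at the aryl bromides.

Step 7
Reactants: 3 4,6-dibromo-2-oxo-2H-pyran-3-yl acetate; 10 2,4-dibromo-1-(ethynyloxy)benzene (2 equiv, added in portions)
Product: 12 2,4-dibromo-6-(2,4-dibromophenoxy)phenyl acetate, via bicyclic lactone 11 (not isolated)
Conditions: PhMe, 100 °C, sealed tube, BHT (cat.)
Reagents that add atoms: none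
Why: Inverse-electron-demand Diels–Alder reaction in which the electron-rich triple bond of 10 adds across C3 and C6 of the pyrone, whose LUMO is lowered by the lactone carbonyl and the two bromines, to give the bridged lactone 11, which loses CO2 by retro-[4+2] at the reaction temperature because an aromatic ring results. The closest known type is the benzannulation of 2-pyrones with electron-rich alkynes or ketene acetals followed by CO2 extrusion. Ring A is closed by this intermolecular two-bond [4+2] union, which forms target bonds C1–C6 and C4–C5 together with no separate cyclisation, and the ring is aromatic as soon as CO2 leaves. No stereocenter is set, since the two bridgehead centres of 11 are destroyed in the cycloreversion. The step needs regioselectivity, and the polarisation of both partners should secure it: the nucleophilic terminal CH of 10 bonds to the electrophilic C6 of the pyrone with charge build-up at C3 stabilised by the lactone carbonyl, and the oxygen-stabilised alkyne carbon bonds to C3, so the aryloxy group ends ortho to the acetoxy carbon. The aryl ynol ether has no hydrogen for retro-ene loss to a ketene, and the enol is masked as its acetate so that it cannot protonate or add to the ynol ether.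

Step 8
Reactants: 12 2,4-dibromo-6-(2,4-dibromophenoxy)phenyl acetate
Product: 13 2,4-dibromo-6-(2,4-dibromophenoxy)phenol
Conditions: K2CO3 (1.5 equiv), MeOH, 0 °C to rt; aq. NH4Cl work-up
Reagents that add atoms: none
Why: Base-mediated transesterification of an aryl acetate to methyl acetate; the diaryl ether and the aryl bromides are inert, and the phenol is freed on work-up.

**Compound list**

1 | 3-hydroxy-2H-pyran-2-one | OC1=CC=COC1=O | starting material
2 | 4,6-dibromo-3-hydroxy-2H-pyran-2-one | OC1=C(Br)C=C(Br)OC1=O | intermediate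
3 | 4,6-dibromo-2-oxo-2H-pyran-3-yl acetate | CC(=O)OC1=C(Br)C=C(Br)OC1=O | intermediate
4 | 2,4-dibromophenol | Oc1ccc(Br)cc1Br | starting material
5 | 1,2-dibromoethane | BrCCBr | starting material
6 | 2,4-dibromo-1-(2-bromoethoxy)benzene | BrCCOc1ccc(Br)cc1Br | intermediate
7 | 2,4-dibromo-1-(ethenyloxy)benzene | C=COc1ccc(Br)cc1Br | intermediate
8 | 2,4-dibromo-1-(1,2-dibromoethoxy)benzene (racemic) | BrCC(Br)Oc1ccc(Br)cc1Br | intermediate
9 | (Z)-2,4-dibromo-1-[(2-bromoethenyl)oxy]benzene | Br/C=C\Oc1ccc(Br)cc1Br | intermediate
10 | 2,4-dibromo-1-(ethynyloxy)benzene | C#COc1ccc(Br)cc1Br | intermediate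
11 | 1,5-dibromo-8-(2,4-dibromophenoxy)-3-oxo-2-oxabicyclo[2.2.2]octa-5,7-dien-4-yl acetate (racemic; relative configuration of the two bridgeheads fixed by the bridge) | O=C1OC2(Br)C=C(Br)C1(OC(C)=O)C(Oc1ccc(Br)cc1Br)=C2 | intermediate
12 | 2,4-dibromo-6-(2,4-dibromophenoxy)phenyl acetate | CC(=O)Oc1c(Br)cc(Br)cc1Oc1ccc(Br)cc1Br | intermediate
13 | 2,4-dibromo-6-(2,4-dibromophenoxy)phenol | Oc1c(Br)cc(Br)cc1Oc1ccc(Br)cc1Br | target

**Step count**

Total: 8 steps. Longest linear sequence: 6 steps (4 → 6 → 7 → 9 → 10 → 12 → 13; steps 3 to 8).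

**Steps most likely to fail**

1. Step 7 (cycloaddition). The ynol ether may oligomerise or be hydrated faster than it adds to the pyrone, or the cycloaddition may be too slow at temperatures the ynol ether survives, or some bonding may occur in the reversed orientation. Fallback, from 4 to 13, with ring A bought and brominated instead of built: 4 is joined to 2-fluorobenzaldehyde by nucleophilic aromatic substitution (K2CO3, DMAc, 140 °C) to give 2-(2,4-dibromophenoxy)benzaldehyde F1. Baeyer–Villiger oxidation with mCPBA in CH2Cl2 should give 2-(2,4-dibromophenoxy)phenyl formate F2, which K2CO3 in methanol cleaves to 2-(2,4-dibromophenoxy)phenol F3. NBS (2 equiv) in MeCN then brominates ring A ortho and para to the free hydroxyl, ring B being deactivated by its two bromines, and gives 13.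

2. Step 6 (ynol ether formation). tert-Butoxide or tert-butanol may add across the new triple bond, or the terminal ynol ether may oligomerise during work-up, so that no usable solution is obtained. Fallback, from 7 to 12, replacing the alkyne by a ketene acetal that carries its own leaving group: 7 is brominated as in step 5 to 8, and 8 is intercepted with phenol 4 and i-Pr2NEt instead of being eliminated, giving 2-bromo-1,1-bis(2,4-dibromophenoxy)ethane F4. KOt-Bu in THF removes HBr to give 1,1-bis(2,4-dibromophenoxy)ethene F5. Heating F5 with 3 in toluene should give, with the same orientation, the bridged lactone 1,5-dibromo-8,8-bis(2,4-dibromophenoxy)-3-oxo-2-oxabicyclo[2.2.2]oct-5-en-4-yl acetate F6, which loses CO2 to 2,4-dibromo-6,6-bis(2,4-dibromophenoxy)cyclohexa-1,3-dien-1-yl acetate F7. Loss of 2,4-dibromophenol from F7 (DBU if needed) aromatises the ring to 12.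

3. Step 1 (dibromination). The second bromine may enter at C5, or bromine may add across the C5–C6 double bond instead of substituting, giving a mixture of bromopyrones that cannot be purified. Fallback, from 1 to 13, moving the C4 bromine of the target to a late phenol bromination: 1 is brominated once (NBS, 1.0 equiv) to 4-bromo-3-hydroxy-2H-pyran-2-one F8 and acetylated as in step 2 to 4-bromo-2-oxo-2H-pyran-3-yl acetate F9. Cycloaddition with 10 as in step 7 should give, via the bridged lactone 5-bromo-8-(2,4-dibromophenoxy)-3-oxo-2-oxabicyclo[2.2.2]octa-5,7-dien-4-yl acetate F10 and loss of CO2, 2-bromo-6-(2,4-dibromophenoxy)phenyl acetate F11. Methanolysis gives 2-bromo-6-(2,4-dibromophenoxy)phenol F12, whose only free activated position is para to the hydroxyl, so one equivalent of NBS gives 13.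

**Further compounds**

F1 | step 7 | 2-(2,4-dibromophenoxy)benzaldehyde | O=Cc1ccccc1Oc1ccc(Br)cc1Br
F2 | step 7 | 2-(2,4-dibromophenoxy)phenyl formate | O=COc1ccccc1Oc1ccc(Br)cc1Br
F3 | step 7 | 2-(2,4-dibromophenoxy)phenol | Oc1ccccc1Oc1ccc(Br)cc1Br
F4 | step 6 | 2-bromo-1,1-bis(2,4-dibromophenoxy)ethane | BrCC(Oc1ccc(Br)cc1Br)Oc1ccc(Br)cc1Br
F5 | step 6 | 1,1-bis(2,4-dibromophenoxy)ethene | C=C(Oc1ccc(Br)cc1Br)Oc1ccc(Br)cc1Br
F6 | step 6 | 1,5-dibromo-8,8-bis(2,4-dibromophenoxy)-3-oxo-2-oxabicyclo[2.2.2]oct-5-en-4-yl acetate (racemic) | O=C1OC2(Br)C=C(Br)C1(OC(C)=O)C(Oc1ccc(Br)cc1Br)(Oc1ccc(Br)cc1Br)C2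
F7 | step 6 | 2,4-dibromo-6,6-bis(2,4-dibromophenoxy)cyclohexa-1,3-dien-1-yl acetate | CC(=O)OC1=C(Br)C=C(Br)CC1(Oc1ccc(Br)cc1Br)Oc1ccc(Br)cc1Br
F8 | step 1 | 4-bromo-3-hydroxy-2H-pyran-2-one | OC1=C(Br)C=COC1=O
F9 | step 1 | 4-bromo-2-oxo-2H-pyran-3-yl acetate | CC(=O)OC1=C(Br)C=COC1=O
F10 | step 1 | 5-bromo-8-(2,4-dibromophenoxy)-3-oxo-2-oxabicyclo[2.2.2]octa-5,7-dien-4-yl acetate (racemic) | O=C1OC2C=C(Br)C1(OC(C)=O)C(Oc1ccc(Br)cc1Br)=C2
F11 | step 1 | 2-bromo-6-(2,4-dibromophenoxy)phenyl acetate | CC(=O)Oc1c(Br)cccc1Oc1ccc(Br)cc1Br
F12 | step 1 | 2-bromo-6-(2,4-dibromophenoxy)phenol | Oc1c(Br)cccc1Oc1ccc(Br)cc1Br
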